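**Strategy.** The oxane ring (O1; C2 aryl-bearing; C4 carbinol; C6 arylethyl-bearing) is disconnected at C2–C3 and C5–C6. Its C3–C4–C5 segment with the C4 oxygen is a latent acetoacetate, and C2 and C6, the two carbons on O1, are latent aldehyde carbons. One three-component asymmetric Maitland–Japp operation unites a bis-silyl dienolate of methyl acetoacetate, a 3-arylpropanal and O-benzylvanillin: a catalytic enantioselective vinylogous aldol reaction sets C6, then Knoevenagel condensation and reversible oxy-Michael closure build C2 under thermodynamic control. The C3 ester is then excised, the 2,6-cis ketone is reduced to the axial C4 alcohol and the benzyl ethers are removed.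

Key step: step 2

Remark on the chemistry: the (R) antipode of BINOL is assumed to send the dienolate to the Re face of the 3-arylpropanal (5S adduct); the (S) ligand would be used instead if a Mosher ester of a quenched aliquot showed the opposite sense.

**Step 1**
Reactants: 1 1-(benzyloxy)-4-bromo-2-methoxybenzene; 2 prop-2-en-1-ol (allyl alcohol)
Product: 4 3-[4-(benzyloxy)-3-methoxyphenyl]propanal, via enol tautomer 3 (not isolated)
Conditions: Pd(OAc)2 (5 mol%), n-Bu4NCl, NaHCO3, DMF, 80 °C
Reagents that add atoms: none
Why: Heck arylation of an allylic alcohol under ligand-free phase-transfer conditions: the aryl–palladium species adds with the aryl group at the terminal alkene carbon, β-hydride elimination toward the carbinol carbon gives enol 3, and tautomerisation should deliver the saturated aldehyde; no stereocentre is formed.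

**Step 2**
Reactants: 4 3-[4-(benzyloxy)-3-methoxyphenyl]propanal; 5 1-methoxy-1,3-bis(trimethylsilyloxy)buta-1,3-diene; 6 4-(benzyloxy)-3-methoxybenzaldehyde (O-benzylvanillin)
Product: 10 methyl (2S,3R,6S)-2-[4-(benzyloxy)-3-methoxyphenyl]-6-{2-[4-(benzyloxy)-3-methoxyphenyl]ethyl}-4-oxooxane-3-carboxylate, via bis-silyl aldol adduct 7 (not isolated), via hydroxy keto ester 8 (not isolated), via Knoevenagel adduct 9 (not isolated)
Conditions: Ti(OiPr)4/(R)-BINOL (cat.), 4 Å MS, THF, −78 °C to rt; then 6, TFA, CH2Cl2, −78 °C to rt, stirred until the isomer ratio no longer changes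
Reagents that add atoms: none
Why: One-pot asymmetric Maitland–Japp reaction: the BINOL–titanium Lewis acid activates aldehyde 4 and the terminal (γ) carbon of dienolate 5 adds in a vinylogous Mukaiyama aldol reaction to forge C5–C6, giving silylated adduct 7, which TFA desilylates to hydroxy keto ester 8. TFA then promotes Knoevenagel condensation of the doubly activated C3 methylene of 8 with the non-enolisable aldehyde 6 (C2–C3 bond, adduct 9), and the C6 hydroxyl closes the oxane by 6-endo-trig oxy-Michael addition to the alkylidene keto ester. The closest known reaction type is the multicomponent Maitland–Japp synthesis of oxan-4-ones from a β-keto ester derivative and two aldehydes. C6 (S) is set by the chiral catalyst through Re-face attack on 4; C2 is set under thermodynamic control because the oxy-Michael step is reversible at this electron-rich benzylic position, which should place the aryl group equatorial and cis to the C6 side chain, while C3 is epimerisable and is deleted in step 3. The step needs γ- over α-attack of the dienolate and cross- rather than homo-condensation of the two aldehydes: the first is intrinsic to the silyl dienolate, the second is secured by adding 6 only after 4 is consumed and by the fact that only the C3 methylene between two carbonyls is acidic enough to condense.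

**Step 3**
Reactants: 10 methyl (2S,3R,6S)-2-[4-(benzyloxy)-3-methoxyphenyl]-6-{2-[4-(benzyloxy)-3-methoxyphenyl]ethyl}-4-oxooxane-3-carboxylate
Product: 11 (2S,6S)-2-[4-(benzyloxy)-3-methoxyphenyl]-6-{2-[4-(benzyloxy)-3-methoxyphenyl]ethyl}oxan-4-one
Conditions: DMF/H2O (10:1), 160 °C, microwave (sealed vessel), short reaction time
Reagents that add atoms: none
Why: Krapcho-type hydrolytic dealkoxycarbonylation of the β-keto ester removes the C3 activating group, and at this temperature reversible retro-oxy-Michael/oxy-Michael opening at the benzylic C2–O1 bond should funnel any 2,6-trans material into the diequatorial 2,6-cis ketone, while C6, set in step 2, is not part of that equilibrium.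

**Step 4**
Reactants: 11 (2S,6S)-2-[4-(benzyloxy)-3-methoxyphenyl]-6-{2-[4-(benzyloxy)-3-methoxyphenyl]ethyl}oxan-4-one
Product: 12 (2S,4S,6S)-2-[4-(benzyloxy)-3-methoxyphenyl]-6-{2-[4-(benzyloxy)-3-methoxyphenyl]ethyl}oxan-4-ol
Conditions: LiBH(s-Bu)3 (L-Selectride, 1.5 equiv), THF, −78 °C; then sat. aq. NH4Cl
Reagents that add atoms: none
Why: Diastereoselective ketone reduction with a bulky trialkylborohydride: hydride should be delivered along the equatorial trajectory of the chair that holds both C2 and C6 substituents equatorial, so the new C4 hydroxyl is axial and trans to both (4S).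

**Step 5**
Reactants: 12 (2S,4S,6S)-2-[4-(benzyloxy)-3-methoxyphenyl]-6-{2-[4-(benzyloxy)-3-methoxyphenyl]ethyl}oxan-4-ol
Product: 13 (2S,4S,6S)-2-(4-hydroxy-3-methoxyphenyl)-6-[2-(4-hydroxy-3-methoxyphenyl)ethyl]oxan-4-ol
Conditions: H2 (1 atm), Pd/C (10 wt%), EtOAc, rt; stopped as soon as debenzylation is complete
Reagents that add atoms: none
Why: Catalytic hydrogenolysis of the two aryl benzyl ethers, which should cleave much faster than the cyclic benzylic C2–O1 ether under neutral conditions at atmospheric pressure, so the three stereocentres are left untouched.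

**Compound list**

1 | 1-(benzyloxy)-4-bromo-2-methoxybenzene | COc1cc(Br)ccc1OCc1ccccc1 | starting material
2 | prop-2-en-1-ol (allyl alcohol) | C=CCO | starting material
3 | 3-[4-(benzyloxy)-3-methoxyphenyl]prop-1-en-1-ol (enol tautomer, alkene geometry not defined) | COc1cc(CC=CO)ccc1OCc1ccccc1 | intermediate (not isolated)
4 | 3-[4-(benzyloxy)-3-methoxyphenyl]propanal | COc1cc(CCC=O)ccc1OCc1ccccc1 | intermediate
5 | 1-methoxy-1,3-bis(trimethylsilyloxy)buta-1,3-diene (bis-silyl dienolate of methyl acetoacetate) | COC(O[Si](C)(C)C)=CC(=C)O[Si](C)(C)C | starting material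
6 | 4-(benzyloxy)-3-methoxybenzaldehyde (O-benzylvanillin) | COc1cc(C=O)ccc1OCc1ccccc1 | starting material
7 | methyl (5S)-7-[4-(benzyloxy)-3-methoxyphenyl]-3,5-bis(trimethylsilyloxy)hept-2-enoate (enol ether geometry not defined) | COc1cc(CC[C@H](O[Si](C)(C)C)CC(O[Si](C)(C)C)=CC(=O)OC)ccc1OCc1ccccc1 | intermediate (not isolated)
8 | methyl (5S)-7-[4-(benzyloxy)-3-methoxyphenyl]-5-hydroxy-3-oxoheptanoate | COc1cc(CC[C@H](O)CC(=O)CC(=O)OC)ccc1OCc1ccccc1 | intermediate (not isolated)
9 | methyl (5S)-2-[4-(benzyloxy)-3-methoxybenzylidene]-7-[4-(benzyloxy)-3-methoxyphenyl]-5-hydroxy-3-oxoheptanoate (E/Z mixture) | COc1cc(CC[C@H](O)CC(=O)C(=Cc2ccc(OCc3ccccc3)c(OC)c2)C(=O)OC)ccc1OCc1ccccc1 | intermediate (not isolated)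
10 | methyl (2S,3R,6S)-2-[4-(benzyloxy)-3-methoxyphenyl]-6-{2-[4-(benzyloxy)-3-methoxyphenyl]ethyl}-4-oxooxane-3-carboxylate (drawn as the all-equatorial keto tautomer; C3 is epimerisable and enolisable) | COc1cc(CC[C@H]2CC(=O)[C@H](C(=O)OC)[C@@H](c3ccc(OCc4ccccc4)c(OC)c3)O2)ccc1OCc1ccccc1 | intermediate
11 | (2S,6S)-2-[4-(benzyloxy)-3-methoxyphenyl]-6-{2-[4-(benzyloxy)-3-methoxyphenyl]ethyl}oxan-4-one (2,6-cis) | COc1cc(CC[C@H]2CC(=O)C[C@@H](c3ccc(OCc4ccccc4)c(OC)c3)O2)ccc1OCc1ccccc1 | intermediate
12 | (2S,4S,6S)-2-[4-(benzyloxy)-3-methoxyphenyl]-6-{2-[4-(benzyloxy)-3-methoxyphenyl]ethyl}oxan-4-ol (2,6-cis, axial 4-OH) | COc1cc(CC[C@H]2C[C@H](O)C[C@@H](c3ccc(OCc4ccccc4)c(OC)c3)O2)ccc1OCc1ccccc1 | intermediate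
13 | (2S,4S,6S)-2-(4-hydroxy-3-methoxyphenyl)-6-[2-(4-hydroxy-3-methoxyphenyl)ethyl]oxan-4-ol | COc1cc(CC[C@H]2C[C@H](O)C[C@@H](c3ccc(O)c(OC)c3)O2)ccc1O | target

**Step count.** Total: 5 steps. Longest linear sequence: 5 steps (1 → 4 → 10 → 11 → 12 → 13).

**Steps most likely to fail**

1. Step 2 (key step). What may go wrong: insufficient enantiofacial control in the vinylogous aldol addition to an unbranched aliphatic aldehyde, and sluggish Knoevenagel condensation of the electron-rich aryl aldehyde that lets the aldol intermediate dehydrate instead. Fallback: the C6 configuration is set by ketone hydrogenation instead of by C–C bond formation, and the ring is assembled stepwise. Setting out from 4, SnCl2-catalysed homologation with ethyl diazoacetate (Roskamp reaction, CH2Cl2, rt) would give ethyl 5-[4-(benzyloxy)-3-methoxyphenyl]-3-oxopentanoate F1. Noyori hydrogenation of F1 with RuCl2[(S)-BINAP] under H2 in EtOH would give ethyl (3S)-5-[4-(benzyloxy)-3-methoxyphenyl]-3-hydroxypentanoate F2, the benzyl ether being inert to this catalyst. Crossed Claisen condensation of F2 with excess lithium enolate of methyl acetate (LiN(i-Pr)2, MeOAc, THF, −78 to −20 °C) would give 8 as an isolated compound. Compound 8 is then condensed with 6 under TFA in CH2Cl2, and the fallback comes back to the route at 10.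

2. Step 1. What may go wrong: slow oxidative addition of the electron-rich aryl bromide, insertion with the opposite regiochemistry, or β-hydride elimination away from the carbinol carbon, giving branched or allylic-alcohol by-products, together with base-induced self-condensation of the aldehyde. Fallback: the three-carbon chain is attached by organolithium chemistry. Setting out from 1, bromine–lithium exchange (n-BuLi, THF, −78 °C) followed by BF3·OEt2-promoted opening of oxetane would give 3-[4-(benzyloxy)-3-methoxyphenyl]propan-1-ol F3. Oxidation of F3 with Dess–Martin periodinane (CH2Cl2, rt) comes back to the route at 4.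

3. Step 5. What may go wrong: over-reduction, that is, hydrogenolytic opening of the ring at the benzylic C2–O1 bond once the para oxygen is freed. Fallback: a non-reductive debenzylation. Setting out from 12, BCl3 with pentamethylbenzene as cation scavenger (CH2Cl2, −78 °C) should cleave both aryl benzyl ethers while sparing the aryl methyl ethers, and comes back to the route at 13; this fallback makes no new compound (F0).

**Further compounds**

F1 | step 2 | ethyl 5-[4-(benzyloxy)-3-methoxyphenyl]-3-oxopentanoate | COc1cc(CCC(=O)CC(=O)OCC)ccc1OCc1ccccc1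
F2 | step 2 | ethyl (3S)-5-[4-(benzyloxy)-3-methoxyphenyl]-3-hydroxypentanoate | COc1cc(CC[C@H](O)CC(=O)OCC)ccc1OCc1ccccc1
F3 | step 1 | 3-[4-(benzyloxy)-3-methoxyphenyl]propan-1-ol | COc1cc(CCCO)ccc1OCc1ccccc1
F0 | step 5 | none | none
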